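## Retrosynthetic overview

1. Target 22 ⇒ tetraol ketone 18 + (2S,3S)-epoxyangelic acid 20, joined by esterification of the only secondary hydroxyl; 20 comes from angelic acid by one asymmetric epoxidation.
2. 18 ⇒ eudesma-3,7(11)-dien-8-one 15: α-face OsO4 dihydroxylation of Δ3 (C3, C4), and nucleophilic epoxidation/hydrolysis of the 7(11)-enone (C7, C11).
3. 15 ⇒ bicyclic ketone 11 + acetone (aldol condensation); 11 ⇒ trans-hydrindanone 9 by a one-carbon ring expansion in which the quaternary carbon migrates. Ring B (six-membered) is formed last, from the five-membered ring.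
4. 9 ⇒ enedione 4: Luche reduction, Myers reductive transposition (trans fusion, Δ3), re-oxidation.
5. 4 ⇒ 2-methylcyclopentane-1,3-dione 1 + ethyl vinyl ketone 2; ring A is formed first by asymmetric Robinson annulation.

Assumption: angelic acid is taken as a catalogue chemical, and the (S,S)-configured manganese catalyst of step 9 is taken to give the (2S,3S)-epoxide (its mirror-image form is equally available if the sense proves opposite).

Eudesmane numbering is used for positions: C10 is the methyl-bearing ring-fusion carbon, C5 the ring-fusion CH, C8 the ketone, C7 and C11 the carbinols.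

## Route

Step 1
Reactants: 1 2-methylcyclopentane-1,3-dione; 2 pent-1-en-3-one (ethyl vinyl ketone)
Product: 4 (S)-4,7a-dimethyl-2,3,7,7a-tetrahydro-1H-indene-1,5(6H)-dione, via triketone 3 (not isolated)
Conditions: 2 (1.3 equiv), Et3N (1 mol%), neat, 23 °C; then L-phenylalanine (1 equiv), 1 M aq HClO4 (0.5 equiv), MeCN, 80 °C
Reagents that add atoms: none
Why: Michael addition gives achiral triketone 3, and the amino-acid-mediated enamine aldol condensation (Hajos–Parrish–Eder–Sauer–Wiechert reaction) differentiates the two ring carbonyls and sets the quaternary centre (future C10) as S, the sense known for L-amino acids.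

Step 2
Reactants: 4 (S)-4,7a-dimethyl-2,3,7,7a-tetrahydro-1H-indene-1,5(6H)-dione
Product: 5 (1S,5S,7aS)-4,7a-dimethyl-2,3,5,6,7,7a-hexahydro-1H-indene-1,5-diol
Conditions: NaBH4, CeCl3·7H2O, MeOH, −78 → 0 °C
Reagents that add atoms: none
Why: Luche 1,2-reduction of both carbonyls, with hydride adding from the face opposite the angular methyl to give the β allylic alcohol and the β neopentyl alcohol; recrystallisation of the diol brings the material to >98% ee.

Step 3
Reactants: 5 (1S,5S,7aS)-4,7a-dimethyl-2,3,5,6,7,7a-hexahydro-1H-indene-1,5-diol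
Product: 8 (1S,3aS,7aS)-4,7a-dimethyl-2,3,3a,6,7,7a-hexahydro-1H-inden-1-ol, via sulfonylhydrazine adduct 6 (not isolated), via allylic diazene 7 (not isolated)
Conditions: 2-nitrobenzenesulfonylhydrazide (NBSH), PPh3, DEAD, THF, −30 °C; then 23 °C
Reagents that add atoms: none
Why: Myers reductive 1,3-transposition: Mitsunobu displacement inverts the allylic carbinol (the hindered neopentyl alcohol does not react), loss of sulfinate gives diazene 7 on the α face, and the retro-ene loss of N2 delivers hydrogen suprafacially to the ring-fusion carbon, setting the trans fusion (C5–H α) and moving the double bond to Δ3.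

Step 4
Reactants: 8 (1S,3aS,7aS)-4,7a-dimethyl-2,3,3a,6,7,7a-hexahydro-1H-inden-1-ol
Product: 9 (3aS,7aS)-4,7a-dimethyl-2,3,3a,6,7,7a-hexahydro-1H-inden-1-one
Conditions: Dess–Martin periodinane, CH2Cl2, 23 °C
Reagents that add atoms: none
Why: Dess–Martin oxidation of the remaining secondary alcohol; the ring-fusion CH is not α to the new ketone, so no stereocentre can epimerise.

Step 5
Reactants: 9 (3aS,7aS)-4,7a-dimethyl-2,3,3a,6,7,7a-hexahydro-1H-inden-1-one
Product: 11 (4aR,8aR)-5,8a-dimethyl-3,4,4a,7,8,8a-hexahydronaphthalen-2(1H)-one, via dibromomethyl carbinol 10 (not isolated)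
Conditions: CH2Br2, LiTMP, THF, −78 °C; then n-BuLi, −78 → 0 °C; H2O
Reagents that add atoms: dibromomethane, BrCBr
Why: Taguchi–Yamamoto–Nozaki ring enlargement: LiCHBr2 adds to the ketone from the α face, bromine–lithium exchange triggers a carbenoid 1,2-shift in which the more substituted (quaternary) α-carbon migrates with retention and LiBr is lost, so CH2 (C9) is inserted between C10 and the carbonyl (now C8); relief of trans-hydrindanone strain helps.

Step 6
Reactants: 11 (4aR,8aR)-5,8a-dimethyl-3,4,4a,7,8,8a-hexahydronaphthalen-2(1H)-one; 12 acetone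
Product: 15 (4aR,8aR)-5,8a-dimethyl-3-(propan-2-ylidene)-3,4,4a,7,8,8a-hexahydronaphthalen-2(1H)-one (eudesma-3,7(11)-dien-8-one), via aldol adduct 13 (not isolated), via mesylate 14 (not isolated)
Conditions: LDA, THF, −78 °C; acetone; MsCl, −78 → 0 °C; DBU, 23 °C
Reagents that add atoms: none
Why: Aldol condensation: kinetic enolisation goes toward C7, away from the neopentyl C9; addition to acetone, mesylation of the aldolate in the flask and E1cB elimination give the conjugated isopropylidene ketone, with no new stereocentre.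

Step 7
Reactants: 15 eudesma-3,7(11)-dien-8-one
Product: 17 (3S,4aR,8aR)-3-hydroxy-3-(2-hydroxypropan-2-yl)-5,8a-dimethyl-3,4,4a,7,8,8a-hexahydronaphthalen-2(1H)-one (7α,11-dihydroxyeudesm-3-en-8-one), via epoxide 16 (not isolated)
Conditions: 30% aq H2O2, LiOH, THF–H2O, 0 → 23 °C; then aq HClO4 (pH 1), 23 °C
Reagents that add atoms: hydrogen peroxide, OO; water, O
Why: Weitz–Scheffer nucleophilic epoxidation: hydroperoxide adds to C11 and the ring enolate closes on oxygen along the axial (α) trajectory of the rigid trans-decalin, which sets C7 and leaves the bulky C11 group equatorial; acid then opens the epoxide at the tertiary C11 (SN1-like), so the C7–O bond and its configuration are kept.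

Step 8
Reactants: 17 7α,11-dihydroxyeudesm-3-en-8-one
Product: 18 (3S,4aR,5S,6R,8aR)-3,5,6-trihydroxy-3-(2-hydroxypropan-2-yl)-5,8a-dimethyloctahydronaphthalen-2(1H)-one (3α,4α,7α,11-tetrahydroxyeudesman-8-one)
Conditions: OsO4 (5 mol%), NMO, acetone–H2O, 23 °C
Reagents that add atoms: N-methylmorpholine N-oxide, C[N+]1([O-])CCOCC1; water, O
Why: Upjohn syn-dihydroxylation; OsO4 adds to the trisubstituted Δ3 alkene from the α face, opposite the axial angular methyl, setting C3 (α-OH) and C4 (α-OH, β-methyl) as the cis-diol.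

Step 9
Reactants: 19 (Z)-2-methylbut-2-enoic acid (angelic acid)
Product: 20 (2S,3S)-2,3-dimethyloxirane-2-carboxylic acid
Conditions: Mn(OTf)2((S,S)-PDP) (1 mol%; PDP = 1,1'-bis(pyridin-2-ylmethyl)-2,2'-bipyrrolidine), 2-ethylhexanoic acid, 30% aq H2O2 (slow addition), MeCN, −30 °C
Reagents that add atoms: hydrogen peroxide, OO
Why: Proposed new method: the divalent manganese catalyst, a carboxylic acid and H2O2 give an electrophilic oxo-manganese carboxylate (pentavalent manganese) by acid-assisted O–O heterolysis; concerted oxygen transfer keeps the Z geometry (C3-methyl cis to CO2H) while the C2-symmetric bipyrrolidine pocket selects the olefin face, so both epoxide centres are set in one step, and a free CO2H should be tolerated because carboxylic acids are the normal co-ligands of this catalyst; the closest known reaction is the manganese–aminopyridine-catalysed asymmetric epoxidation of α,β-unsaturated esters and amides with H2O2 and a carboxylic acid additive, not yet shown on a free Z-trisubstituted α,β-unsaturated acid.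

Step 10
Reactants: 18 3α,4α,7α,11-tetrahydroxyeudesman-8-one; 20 (2S,3S)-2,3-dimethyloxirane-2-carboxylic acid
Product: 22 (1S,2R,4aR,7S,8aR)-1,7-dihydroxy-7-(2-hydroxypropan-2-yl)-1,4a-dimethyl-6-oxodecahydronaphthalen-2-yl (2S,3S)-2,3-dimethyloxirane-2-carboxylate, via mixed anhydride 21 (not isolated)
Conditions: 20, 2,4,6-trichlorobenzoyl chloride, Et3N, THF, 23 °C; then 18, DMAP, toluene, 40 °C
Reagents that add atoms: none
Why: Yamaguchi esterification; only the secondary 3α-hydroxyl is acylated, the three tertiary hydroxyls are inert and no stereocentre is touched.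

## Compound list

1 | 2-methylcyclopentane-1,3-dione | CC1C(=O)CCC1=O | starting material
2 | pent-1-en-3-one (ethyl vinyl ketone) | CCC(=O)C=C | starting material
3 | 2-methyl-2-(3-oxopentyl)cyclopentane-1,3-dione | CCC(=O)CCC1(C)C(=O)CCC1=O | intermediate
4 | (S)-4,7a-dimethyl-2,3,7,7a-tetrahydro-1H-indene-1,5(6H)-dione | O=C1CC[C@]2(C)C(=O)CCC2=C1C | intermediate
5 | (1S,5S,7aS)-4,7a-dimethyl-2,3,5,6,7,7a-hexahydro-1H-indene-1,5-diol | O[C@H]1CC[C@]2(C)[C@@H](O)CCC2=C1C | intermediate
6 | 1-[(1S,5R,7aS)-1-hydroxy-4,7a-dimethyl-2,3,5,6,7,7a-hexahydro-1H-inden-5-yl]-1-(2-nitrophenylsulfonyl)hydrazine | NN([C@@H]1CC[C@]2(C)[C@@H](O)CCC2=C1C)S(=O)(=O)c1ccccc1[N+](=O)[O-] | intermediate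
7 | (1S,5R,7aS)-5-diazenyl-4,7a-dimethyl-2,3,5,6,7,7a-hexahydro-1H-inden-1-ol | N=N[C@@H]1CC[C@]2(C)[C@@H](O)CCC2=C1C | intermediate
8 | (1S,3aS,7aS)-4,7a-dimethyl-2,3,3a,6,7,7a-hexahydro-1H-inden-1-ol (trans-fused) | CC1=CCC[C@]2(C)[C@@H](O)CC[C@@H]12 | intermediate
9 | (3aS,7aS)-4,7a-dimethyl-2,3,3a,6,7,7a-hexahydro-1H-inden-1-one | CC1=CCC[C@]2(C)C(=O)CC[C@@H]12 | intermediate
10 | (1S,3aS,7aS)-1-(dibromomethyl)-4,7a-dimethyl-2,3,3a,6,7,7a-hexahydro-1H-inden-1-ol | CC1=CCC[C@]2(C)[C@](O)(C(Br)Br)CC[C@@H]12 | intermediate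
11 | (4aR,8aR)-5,8a-dimethyl-3,4,4a,7,8,8a-hexahydronaphthalen-2(1H)-one | CC1=CCC[C@]2(C)CC(=O)CC[C@@H]12 | intermediate
12 | acetone | CC(C)=O | starting material
13 | (3R,4aR,8aR)-3-(2-hydroxypropan-2-yl)-5,8a-dimethyl-3,4,4a,7,8,8a-hexahydronaphthalen-2(1H)-one (side chain equatorial; C7 configuration is lost in the next event) | CC1=CCC[C@]2(C)CC(=O)[C@@H](C(C)(C)O)C[C@@H]12 | intermediate
14 | methanesulfonate of the tertiary alcohol of 13 | CC1=CCC[C@]2(C)CC(=O)[C@@H](C(C)(C)OS(C)(=O)=O)C[C@@H]12 | intermediate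
15 | (4aR,8aR)-5,8a-dimethyl-3-(propan-2-ylidene)-3,4,4a,7,8,8a-hexahydronaphthalen-2(1H)-one (eudesma-3,7(11)-dien-8-one) | CC1=CCC[C@]2(C)CC(=O)C(=C(C)C)C[C@@H]12 | intermediate
16 | 7α,11-epoxyeudesm-3-en-8-one (spiro-epoxide across C7/C11, oxygen axial on the α face, 7S) | CC1=CCC[C@]2(C)CC(=O)[C@]3(OC3(C)C)C[C@@H]12 | intermediate
17 | (3S,4aR,8aR)-3-hydroxy-3-(2-hydroxypropan-2-yl)-5,8a-dimethyl-3,4,4a,7,8,8a-hexahydronaphthalen-2(1H)-one (7α,11-dihydroxyeudesm-3-en-8-one) | CC1=CCC[C@]2(C)CC(=O)[C@@](O)(C(C)(C)O)C[C@@H]12 | intermediate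
18 | (3S,4aR,5S,6R,8aR)-3,5,6-trihydroxy-3-(2-hydroxypropan-2-yl)-5,8a-dimethyloctahydronaphthalen-2(1H)-one (3α,4α,7α,11-tetrahydroxyeudesman-8-one) | O[C@@H]1CC[C@]2(C)CC(=O)[C@@](O)(C(C)(C)O)C[C@H]2[C@]1(C)O | intermediate
19 | (Z)-2-methylbut-2-enoic acid (angelic acid) | C/C=C(/C)C(=O)O | starting material
20 | (2S,3S)-2,3-dimethyloxirane-2-carboxylic acid | C[C@@H]1O[C@]1(C)C(=O)O | intermediate
21 | (2S,3S)-2,3-dimethyloxirane-2-carboxylic 2,4,6-trichlorobenzoic anhydride | C[C@@H]1O[C@]1(C)C(=O)OC(=O)c1c(Cl)cc(Cl)cc1Cl | intermediate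
22 | (1S,2R,4aR,7S,8aR)-1,7-dihydroxy-7-(2-hydroxypropan-2-yl)-1,4a-dimethyl-6-oxodecahydronaphthalen-2-yl (2S,3S)-2,3-dimethyloxirane-2-carboxylate | C[C@@H]1O[C@]1(C)C(=O)O[C@@H]1CC[C@]2(C)CC(=O)[C@@](O)(C(C)(C)O)C[C@H]2[C@]1(C)O | target

## Step count and risks

Total step count: 10. Longest linear sequence: 9 (steps 1–8 and 10).

The three steps most likely to fail:

Step 9 (the proposed epoxidation). The electron-poor, trisubstituted free acid may react slowly, or with modest or reversed enantioselectivity. The fallback uses known chemistry, sets out from 19 and comes back at 20, and costs two more steps. LiAlH4 in Et2O at 0 °C reduces 19 to (Z)-2-methylbut-2-en-1-ol F1. Sharpless asymmetric epoxidation (Ti(OiPr)4, D-(−)-diethyl tartrate, t-BuOOH, 4 Å sieves, CH2Cl2, −20 °C) gives [(2R,3S)-2,3-dimethyloxiran-2-yl]methanol F2. Oxidation with catalytic RuCl3 and NaIO4 returns acid 20.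

Step 5 (ring expansion). Dibromomethyllithium may enolise the hindered ketone instead of adding, and butyl bromide formed in the flask can alkylate the product enolate. The fallback sets out from 9 and comes back at 11, going stepwise through an isolable adduct. Lithiated chloromethyl p-tolyl sulfoxide (LDA, THF, −78 °C) adds to 9 to give the α-chloro-β-hydroxy sulfoxide F3, which is purified. Treatment with t-BuMgCl and then i-PrMgCl effects sulfoxide–magnesium exchange and a magnesium-carbenoid 1,2-shift to 11. No dibromomethyllithium, lithium–bromine exchange or alkyl bromide is involved.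

Step 7 (C7 configuration). Enolate closure on the β face would give the C7 epimer, and tertiary epoxide opening can be accompanied by elimination. The fallback sets out from 15 and comes back at 18, replacing steps 7 and 8, and controls C7 by a different element. Luche reduction (NaBH4, CeCl3·7H2O) gives the axial allylic alcohol eudesma-3,7(11)-dien-8β-ol F4. OsO4/NMO then dihydroxylates both alkenes from the α face, the tetrasubstituted one anti to the axial allylic hydroxyl (Kishi's rule), to give eudesmane-3α,4α,7α,8β,11-pentaol F5. Phenylboronic acid masks the two 1,2-diols as the bis(phenylboronate) F6, Dess–Martin oxidation of the one free hydroxyl at C8 gives the keto bis(phenylboronate) F7, and exchange with aqueous sorbitol–Na2CO3 releases 18.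

Further compounds
F1 | step 9 | (Z)-2-methylbut-2-en-1-ol | C/C=C(/C)CO
F2 | step 9 | [(2R,3S)-2,3-dimethyloxiran-2-yl]methanol | C[C@@H]1O[C@]1(C)CO
F3 | step 5 | (1S,3aS,7aS)-1-[chloro(4-methylphenylsulfinyl)methyl]-4,7a-dimethyl-2,3,3a,6,7,7a-hexahydro-1H-inden-1-ol (mixture at the CHCl and sulfur centres) | CC1=CCC[C@]2(C)[C@](O)(C(Cl)S(=O)c3ccc(C)cc3)CC[C@@H]12
F4 | step 7 | (2R,4aR,8aR)-5,8a-dimethyl-3-(propan-2-ylidene)-1,2,3,4,4a,7,8,8a-octahydronaphthalen-2-ol (eudesma-3,7(11)-dien-8β-ol) | CC1=CCC[C@]2(C)C[C@@H](O)C(=C(C)C)C[C@@H]12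
F5 | step 7 | eudesmane-3α,4α,7α,8β,11-pentaol | O[C@@H]1CC[C@]2(C)C[C@@H](O)[C@@](O)(C(C)(C)O)C[C@H]2[C@]1(C)O
F6 | step 7 | 3,4:7,11-bis-O-(phenylboranediyl)eudesmane-3α,4α,7α,8β,11-pentaol | c1ccccc1B2O[C@@H]3CC[C@]4(C)C[C@@H](O)[C@]5(OB(c6ccccc6)OC5(C)C)C[C@H]4[C@]3(C)O2
F7 | step 7 | 3,4:7,11-bis-O-(phenylboranediyl)-3α,4α,7α,11-tetrahydroxyeudesman-8-one | c1ccccc1B2O[C@@H]3CC[C@]4(C)CC(=O)[C@]5(OB(c6ccccc6)OC5(C)C)C[C@H]4[C@]3(C)O2
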